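Which temperature leaves the most target after 20 min, given a partner that decays and is also quenched by the protic impurity?

    partner + protic impurity → quenched reagent (k1 = 16 /M/min, Ea1 = 51.0 kJ/mol)
    partner → decomposed reagent (k2 = 0.019 /min, Ea2 = 95.0 kJ/mol)
    starting material → decomposition product (k3 = 1.7 × 10⁻⁵ /min, Ea3 = 116 kJ/mol)
    starting material + partner ⇌ target + by-product (K4 = 0.57, k4 = 0.75 /M/min, Ea4 = 76.0 kJ/mol, ΔH4 = −46.0 kJ/mol)
    (constants at 70 °C)

| flask | starting material | partner | protic impurity | temperature | time |
|---|---|---|---|---|---|
| Monday's | 0.040 M | 0.950 equiv | 0.0200 M | 110 °C | 20 min |
| Saturday's | 0.040 M | 0.950 equiv | 0.0200 M | 90 °C | 20 min |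
| Tuesday's | 0.040 M | 0.950 equiv | 0.0200 M | 70 °C | 20 min |

- at 70 °C the constants are as listed, elsewhere as the activation energies and enthalpies make them

- which flask leads in amount of target, in percent of the starting material charged ("all alike" within 1.5 percentage points) (Monday's / Saturday's / Tuesday's / all alike)
- how much target is there at the end, in percent of the starting material charged: Monday's
- how much target is there at the end, in percent of the starting material charged: Saturday's
- how much target is there at the end, in percent of the starting material charged: Tuesday's

Turned into a time, the partner's decay in Tuesday's flask takes 52.6 min, against a run of 20 min. The ratio of the two gives one number: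

N = k(decay) · t = 0.380 for Tuesday's, 12.3 for Monday's

N is the count of partner lifetimes that fit into the run. Tuesday's flask has N below one, so decay by itself should leave part of its partner at the end of the run. Monday's has N far above one, so decay should carry its partner far down early in the run, and the reversible step can then run target and by-product back. Saturday's lies between, so my order is Tuesday's, Saturday's, Monday's.

Is one number enough? The forward race gives a first test:

k(decay) / (k(forward) · c(starting material)) = 0.633 for Tuesday's

From coldest to hottest flask this ratio grows by a factor of 2.00, whereas N grows by 32. Both numbers rise from the coldest to the hottest flask, so the order stands. For the amounts N is not enough. In Tuesday's flask the impurity's rate constant at its charge, 0.320 /min, is about ten times the forward step's 0.0300 /min, so the impurity should claim partner ahead of the forward step, and subtracting its 0.0200 M from the partner charge leaves about 0.0180 M. The equilibrium constant also falls from 0.570 in Tuesday's flask to 0.106 in Monday's. My reckoning stops at the order.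

The forecast gives amounts as well: 1.9% for Monday's, 11% for Saturday's and 16.7% for Tuesday's, with Tuesday's ahead. Its ground: “Hot flasks therefore peak early and then erode.”

The simulation gives 1.91%, 11.1% and 16.5% in the same order, so Tuesday's leads. Monday's N of 12.3 goes with 0.164% of its partner charge left at 20.0 min, Tuesday's N of 0.380 with 17.6%. With 3.80 equiv of partner in Tuesday's flask, N stays 0.380, so decay by itself would leave 0.0903 M of the free partner. That flask holds 0.0720 M of partner and 0.0240 M of by-product, with target at 60.0%.

The numbers of this flask are made up; the rest is arithmetic.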